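**Assumption:** the target SMILES gives no descriptor for the C6'–C8 biaryl axis, so the axis is treated as configurationally undefined and no atropselectivity is demanded.

## Analysis of the target

- The target (C30H26O12) consists of two flavan-3-ol units. Each is a chroman (rings A and C) carrying a catechol ring B at C2, and the two units are joined by a single aryl–aryl bond.
- The upper unit is (2R,3R), 2,3-cis, which is the configuration of (−)-epicatechin. The lower unit is (2R,3S), 2,3-trans, which is the configuration of (+)-catechin. The four stereocentres form two remote pairs that do not influence each other.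
- The only bond that is not already present in the two natural monomers runs from C6' of ring B of the upper unit (ortho to C1', para to O3') to C8 of ring A of the lower unit (between C7–OH and C8a–O1).
- This bond is the feature the strategy is tied to. C6' is the one unsubstituted β-carbon of the ortho-quinone that corresponds to ring B of the upper unit (enone C4'=O/C5'=C6'). C8 is the most nucleophilic carbon of the phloroglucinol-type ring A of the lower unit. The bond therefore has the polarity of a quinone–arene conjugate addition.
- The axis carries three ortho substituents (C2 of the upper chroman, O7 and O1 of the lower unit), so rotation is hindered.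
- Sensitive groups: eight phenolic hydroxyls (two catechols that oxidise readily, above all as phenolates) and two secondary alcohols. The benzylic C2–O1 ether para to the 4'-OH can open to a quinone methide under base or heat, which epimerises C2.
- The difficulty is one of selectivity. The two monomers differ only at C3, yet one must act as acceptor through ring B and the other as donor through ring A. There are two oxidisable catechols and four nucleophilic ring-A carbons (C6 and C8 of each unit). C6' cannot be reached by electrophilic substitution on a protected monomer, because ring A reacts first.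

## Retrosynthetic reasoning

**11 to 10.** The final operation on a polar, air-sensitive decaol should be neutral and leave only volatile by-products. The four phenols of the lower unit are therefore carried as benzyl ethers in 10 and released by hydrogenolysis.

**10 to 9.** The three hydroxyls O3, O5 and O7 of the upper unit are carried as acetates in 9 and removed by acid-catalysed methanolysis. They are not ornamental: they silence ring A and O3 of the upper unit during the key step.

**9 to 7 plus 2 (via 8), and 7 to 6.** The C6'–C8 biaryl bond is cut. This is the only bond absent from 1 and 3, so all four stereocentres stay in purchased material and the two halves are of equal size. The cut follows the innate polarity: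

- Ring B of the upper unit at the quinone oxidation level (7) is an acceptor whose only free β-carbon is C6'.
- Ring A of 2 is a donor whose reactive carbon is C8.
- Adduct 8 is simply the keto tautomer of 9, so neither carbon needs a halide or a boron group.

The forward reaction must pick one donor ring out of four arenes, one carbon on each partner, and stop after one addition. The protecting groups are assigned to do this: ethers on the donor 2, esters on the acceptor, and the only free catechol in the flask is the one in 6 that is to be oxidised to 7.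

**6 to 5 to 4 to 3.** Compound 6 needs acyl groups on O3, O5 and O7 but none on the catechol. The catechol of 3 is therefore masked first as a diphenylmethylene ketal (4); it is the only pair of hydroxyls that can close a five-membered ring. The remaining hydroxyls are then acetylated (5), and the ketal is removed by hydrogenolysis, to which esters are inert.

**2 to 1.** One-step tetra-O-benzylation of 1. Under carbonate base only the phenols react; the free C3–OH of 2 is harmless later.

## Alternatives that were turned down

**Alternative 1:** the textbook route. The same C6'–C8 bond is cut as a Suzuki–Miyaura cross-coupling of two pre-functionalised, fully benzylated monomers: 8-bromo-5,7,3',4'-tetra-O-benzyl-(+)-catechin A1 (from 2 by electrophilic bromination) and the 6'-pinacolboronate of 5,7,3',4'-tetra-O-benzyl-(−)-epicatechin A2. The forward key step is the palladium-catalysed union of A1 and A2 to a tri-ortho-substituted biaryl. It was turned down for three reasons: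

- A2 has no short access. On any ether-protected epicatechin, electrophilic halogenation goes to ring A, so ring B would have to be halogenated before the flavan is built. That means a de novo synthesis of the epicatechin skeleton with its two stereocentres.
- Both carbons pay for a leaving group that the target does not contain, at a cost of at least three extra steps.
- The coupling joins a 2,6-dioxygenated aryl (slow oxidative addition as the halide, easy protodeboronation as the boronate) to an ortho-branched partner.

A shortened variant that borrows the acetate pattern of the chosen route is kept only as the fallback for step 5.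

**Alternative 2:** do not join two flavans. Ring C of the upper unit is cut at O1–C2 and C2–C3, and the epicatechin unit is built on the biaryl aldehyde A3, which would come from A1 and a small ortho-formyl arylboron partner. The forward key step is olefination of A3 to the (E)-1,3-diarylpropene A4, asymmetric dihydroxylation of A4 and ring closure to a 2,3-trans flavan, followed by inversion at C3 through oxidation and hydride reduction. It was turned down because:

- the easy biaryl coupling is bought with about eight further steps;
- C2 and C3 of the upper unit would have to be created next to a bulky ortho-aryl group;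
- the cis relationship needs a redox detour;
- all of this rebuilds a unit that is sold as 3.

**Alternative 3:** a temporary tether. The same biaryl bond is made intramolecularly after linking O3 of the upper unit to O7 of the lower unit through a diisopropylsilylene bridge, as in A5. The forward key step is oxidation of the catechol of A5 and conjugate addition within the tethered pair, closing a nine-membered ring (C6'–C1'–C2–C3–O3–Si–O7–C7–C8), followed by removal of silicon. It was turned down because:

- O7 lies between C6 and C8, so the tether brings both carbons equally close and leaves the one open regiochemical question on the donor unanswered;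
- a silyl group on O7 weakens the donor ring;
- the nine-membered ring around a twisted biaryl is strained, and a longer tether gives up the proximity;
- A5 requires O7 of the catechin unit to be told apart from O5, and O3 of the epicatechin unit from its phenols, which costs at least four more protecting-group steps.

Key step: step 5

## Route

Step 1
Reactants: 1 (+)-catechin
Product: 2 5,7,3',4'-tetra-O-benzyl-(+)-catechin
Conditions: BnBr (4.4 equiv), K2CO3, DMF, 0 °C → rt, Ar
Reagents that add atoms: benzyl bromide, BrCc1ccccc1
Why: Williamson etherification; carbonate deprotonates only the four phenols, so the secondary C3–OH stays free and C2/C3 are untouched. The ethers make ring B non-oxidisable and turn ring A into an ether-type donor that reacts at C8.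

Step 2
Reactants: 3 (−)-epicatechin
Product: 4 3',4'-O-(diphenylmethylene)-(−)-epicatechin
Conditions: Ph2CCl2 (1.3 equiv), K2CO3, MeCN, rt, Ar; dilute-acid work-up
Reagents that add atoms: dichlorodiphenylmethane, ClC(Cl)(c1ccccc1)c1ccccc1
Why: Twofold O-alkylation (ketalisation); only the ortho-dihydroxy pair of ring B can close a five-membered 2,2-diphenyl-1,3-benzodioxole, and acyclic chloro-benzhydryl ethers formed at ring A hydrolyse on work-up. This is the known selective catechol protection of flavan-3-ols; no stereocentre is involved.

Step 3
Reactants: 4 3',4'-O-(diphenylmethylene)-(−)-epicatechin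
Product: 5 3,5,7-tri-O-acetyl-3',4'-O-(diphenylmethylene)-(−)-epicatechin
Conditions: Ac2O, pyridine, DMAP (cat.), CH2Cl2, 0 °C → rt
Reagents that add atoms: acetic anhydride, CC(=O)OC(C)=O
Why: DMAP-catalysed acylation of the two ring-A phenols and the axial C3–OH; the ketal is inert. The acetates later make ring A of the upper unit a poor nucleophile and keep O3 from adding to the quinone.

Step 4
Reactants: 5 3,5,7-tri-O-acetyl-3',4'-O-(diphenylmethylene)-(−)-epicatechin
Product: 6 3,5,7-tri-O-acetyl-(−)-epicatechin
Conditions: H2 (1 atm), Pd(OH)2/C, EtOAc, rt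
Reagents that add atoms: none
Why: Hydrogenolysis of the two doubly benzylic C–O bonds of the ketal frees the catechol; aryl and alkyl acetates and the C2–O1 ether of the flavan are expected to survive these neutral conditions.

Step 5
Reactants: 6 3,5,7-tri-O-acetyl-(−)-epicatechin, 2 5,7,3',4'-tetra-O-benzyl-(+)-catechin
Product: 9 3,5,7-tri-O-acetyl-(−)-epicatechin-(6'→8)-5,7,3',4'-tetra-O-benzyl-(+)-catechin, via ortho-quinone 7 (not isolated), via dienone adduct 8 (not isolated)
Conditions: Ag2O (3 equiv), Na2SO4, CH2Cl2, −20 → 0 °C, filter cold under Ar; filtrate added slowly to 2 (3 equiv), Sc(OTf)3 (10 mol %), CH2Cl2, −40 → 0 °C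
Reagents that add atoms: none
Why: Ag2O dehydrogenates the only free catechol present (ring B of 6) to ortho-quinone 7, and the cold filtrate is run into an excess of 2 so that 7 always meets the donor and not the product. Sc(OTf)3 chelates the 1,2-dicarbonyl unit and C8 of ring A of 2 adds to C6' of 7 in a Friedel–Crafts-type conjugate (Michael) addition; loss of the C8 proton gives dienone 8, which enolises to catechol 9, so no halide or boron is needed on either carbon. The closest known reaction type is the formation of 6'→8-linked dehydrodicatechins when a flavan-3-ol ortho-quinone is attacked by ring A of a second flavan-3-ol, together with the acid-catalysed arylation of quinones by alkoxyarenes. No ring is closed: the step forms the one biaryl bond that joins the two units, between two carbons that both carried hydrogen. No stereocentre is created; C2 and C3 of both units come unchanged from 1 and 3, the sp3 carbon C6' of 8 is transient, and the biaryl axis is not defined in the target. Chemoselectivity rests on the protecting groups: only 6 can be oxidised because 2 has no free phenol, and ring A of 2 (three alkoxy donors) is far more nucleophilic than the diacetoxy ring A of 7 or either ring B. Site selectivity rests on structure: C6' is the only unsubstituted β-carbon of the quinone (C1' is blocked) and is the position carbon nucleophiles take, C8 of 2 is flanked by O1 tied back in the pyran and is the usual site of electrophilic attack on 5,7-di-O-benzyl flavan-3-ols (C6 lies between two benzyloxy groups), and O-arylation is excluded because 2 has no phenolic OH. Low temperature and a non-basic medium are chosen to keep 7 from tautomerising at C2 to a quinone methide, which would erase the C2 configuration.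

Step 6
Reactants: 9 3,5,7-tri-O-acetyl-(−)-epicatechin-(6'→8)-5,7,3',4'-tetra-O-benzyl-(+)-catechin
Product: 10 (−)-epicatechin-(6'→8)-5,7,3',4'-tetra-O-benzyl-(+)-catechin
Conditions: HCl (0.5 M) in MeOH/THF, rt, Ar
Reagents that add atoms: none
Why: Acid-catalysed transesterification removes the two aryl acetates and the secondary acetate as methyl acetate; benzyl ethers and the biaryl are inert. The acidic medium avoids phenolates, and with them air oxidation of the free catechol and base-induced opening at C2.

Step 7
Reactants: 10 (−)-epicatechin-(6'→8)-5,7,3',4'-tetra-O-benzyl-(+)-catechin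
Product: 11 (−)-epicatechin-(6'→8)-(+)-catechin (target, CNP0353739.2)
Conditions: H2 (1 atm), Pd(OH)2/C, THF/MeOH, rt; filter under Ar, concentrate, lyophilise
Reagents that add atoms: none
Why: Hydrogenolysis of four aryl benzyl ethers under neutral conditions is the standard endgame for flavan-3-ols; the only by-product is volatile and no stereocentre is touched.

## Compound list

1 | (+)-catechin, (2R,3S) | Oc1cc(O)c2c(c1)O[C@H](c1ccc(O)c(O)c1)[C@@H](O)C2 | starting material
2 | 5,7,3',4'-tetra-O-benzyl-(+)-catechin, (2R,3S) | O(Cc1ccccc1)c1cc(OCc2ccccc2)c2c(c1)O[C@H](c1ccc(OCc3ccccc3)c(OCc3ccccc3)c1)[C@@H](O)C2 | intermediate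
3 | (−)-epicatechin, (2R,3R) | Oc1cc(O)c2c(c1)O[C@H](c1ccc(O)c(O)c1)[C@H](O)C2 | starting material
4 | 3',4'-O-(diphenylmethylene)-(−)-epicatechin, (2R,3R) | Oc1cc(O)c2c(c1)O[C@H](c1ccc3OC(c4ccccc4)(c4ccccc4)Oc3c1)[C@H](O)C2 | intermediate
5 | 3,5,7-tri-O-acetyl-3',4'-O-(diphenylmethylene)-(−)-epicatechin, (2R,3R) | CC(=O)Oc1cc(OC(C)=O)c2c(c1)O[C@H](c1ccc3OC(c4ccccc4)(c4ccccc4)Oc3c1)[C@H](OC(C)=O)C2 | intermediate
6 | 3,5,7-tri-O-acetyl-(−)-epicatechin, (2R,3R) | CC(=O)Oc1cc(OC(C)=O)c2c(c1)O[C@H](c1ccc(O)c(O)c1)[C@H](OC(C)=O)C2 | intermediate
7 | ortho-quinone of 6 (ring B as 3',4'-dione), (2R,3R) | CC(=O)Oc1cc(OC(C)=O)c2c(c1)O[C@H](C1=CC(=O)C(=O)C=C1)[C@H](OC(C)=O)C2 | intermediate (not isolated)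
8 | dienone adduct, keto tautomer of 9 with sp3 C6' of undefined configuration; upper unit (2R,3R), lower unit (2R,3S) | CC(=O)Oc1cc(OC(C)=O)c2c(c1)O[C@H](C1=CC(=O)C(O)=CC1c1c(OCc3ccccc3)cc(OCc3ccccc3)c3c1O[C@H](c1ccc(OCc4ccccc4)c(OCc4ccccc4)c1)[C@@H](O)C3)[C@H](OC(C)=O)C2 | intermediate (not isolated)
9 | 3,5,7-tri-O-acetyl-(−)-epicatechin-(6'→8)-5,7,3',4'-tetra-O-benzyl-(+)-catechin; upper (2R,3R), lower (2R,3S) | CC(=O)Oc1cc(OC(C)=O)c2c(c1)O[C@H](c1cc(O)c(O)cc1-c1c(OCc3ccccc3)cc(OCc3ccccc3)c3c1O[C@H](c1ccc(OCc4ccccc4)c(OCc4ccccc4)c1)[C@@H](O)C3)[C@H](OC(C)=O)C2 | intermediate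
10 | (−)-epicatechin-(6'→8)-5,7,3',4'-tetra-O-benzyl-(+)-catechin; upper (2R,3R), lower (2R,3S) | Oc1cc(O)c2c(c1)O[C@H](c1cc(O)c(O)cc1-c1c(OCc3ccccc3)cc(OCc3ccccc3)c3c1O[C@H](c1ccc(OCc4ccccc4)c(OCc4ccccc4)c1)[C@@H](O)C3)[C@H](O)C2 | intermediate
11 | (−)-epicatechin-(6'→8)-(+)-catechin; upper (2R,3R), lower (2R,3S) | Oc1cc(O)c2c(c1)O[C@H](c1cc(O)c(O)cc1-c1c(O)cc(O)c3c1O[C@H](c1ccc(O)c(O)c1)[C@@H](O)C3)[C@H](O)C2 | target

## Step count and least certain steps

Total: 7 steps. Longest linear sequence: 6 steps (3 → 4 → 5 → 6 → 9 → 10 → 11); step 1 is a one-step side branch that joins at step 5.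

**Step 5 (key step).** Most likely to go wrong:

- Redox exchange between the newly formed, more electron-rich catechol of 9 and unreacted 7, leading to over-oxidation and a second arylation. Inverse addition into excess 2 is meant to limit this.
- Tautomerisation of 7 at C2 to a quinone methide, with loss of the C2 configuration.
- Slow addition, because an ether-type donor is weaker than a free phloroglucinol and depends fully on Lewis-acid activation.
- Partial attack through C6 of 2.

Fallback (sets out from 5 and 2, comes back at 11):

- Ring B of 5 would be brominated with N-bromosuccinimide in MeCN at 0 °C to give 6'-bromo-3,5,7-tri-O-acetyl-3',4'-O-(diphenylmethylene)-(−)-epicatechin F1. Ring A is held back by its acetoxy groups, and C6' is para to O3' of the benzodioxole.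
- 2 would be brominated at C8 (N-bromosuccinimide, CH2Cl2, −78 °C) to 8-bromo-5,7,3',4'-tetra-O-benzyl-(+)-catechin F2, the same compound as A1.
- Bromine–lithium exchange on F2 (n-BuLi, 2.2 equiv, THF, −78 °C) and trapping with 2-isopropoxy-4,4,5,5-tetramethyl-1,3,2-dioxaborolane should give 8-(4,4,5,5-tetramethyl-1,3,2-dioxaborolan-2-yl)-5,7,3',4'-tetra-O-benzyl-(+)-catechin F3.
- Suzuki–Miyaura coupling of F1 with F3 (Pd(OAc)2, SPhos, K3PO4, toluene/water, 80 °C) should give 3,5,7-tri-O-acetyl-3',4'-O-(diphenylmethylene)-(−)-epicatechin-(6'→8)-5,7,3',4'-tetra-O-benzyl-(+)-catechin F4.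
- K2CO3/MeOH under argon would remove the acetates to give 3',4'-O-(diphenylmethylene)-(−)-epicatechin-(6'→8)-5,7,3',4'-tetra-O-benzyl-(+)-catechin F5. Acetates already lost during the coupling are of no consequence.
- Hydrogenolysis (H2, Pd(OH)2/C) would cleave the four benzyl ethers and the ketal together to give 11.

**Step 2.** Most likely to go wrong: competing alkylation of the ring-A phenolates (intermolecular ketals, C-alkylation) and air oxidation of the catecholate under basic conditions.

Fallback (sets out from 3, comes back at 6):

- 3 would be condensed with PhB(OH)2 (THF/toluene, 4 Å molecular sieves) to the cyclic boronate 3',4'-O-(phenylboranediyl)-(−)-epicatechin F6.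
- F6 would be acetylated in the same flask (Ac2O, pyridine) to 3,5,7-tri-O-acetyl-3',4'-O-(phenylboranediyl)-(−)-epicatechin F7.
- The boronate would be hydrolysed during aqueous work-up to give 6 directly, without passing through 4 and 5.

**Step 6.** Most likely to go wrong: slow methanolysis of the axial secondary acetate at C3. Forcing it would prolong acid exposure and invite ionisation of the para-hydroxybenzylic C2–O1 bond of the upper unit, with epimerisation at C2.

Fallback (sets out from 9, comes back at 10): reductive cleavage of the three acetates with i-Bu2AlH (excess, CH2Cl2/THF, −78 °C) and work-up with aqueous tartaric acid. This replaces acyl transfer to the solvent by hydride reduction and makes no new compound.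

## Further compounds

F1 | step 5 | 6'-bromo-3,5,7-tri-O-acetyl-3',4'-O-(diphenylmethylene)-(−)-epicatechin | CC(=O)Oc1cc(OC(C)=O)c2c(c1)O[C@H](c1cc3OC(c4ccccc4)(c4ccccc4)Oc3cc1Br)[C@H](OC(C)=O)C2
F2 | step 5 | 8-bromo-5,7,3',4'-tetra-O-benzyl-(+)-catechin | Brc1c(OCc2ccccc2)cc(OCc2ccccc2)c2c1O[C@H](c1ccc(OCc3ccccc3)c(OCc3ccccc3)c1)[C@@H](O)C2
F3 | step 5 | 8-(4,4,5,5-tetramethyl-1,3,2-dioxaborolan-2-yl)-5,7,3',4'-tetra-O-benzyl-(+)-catechin | CC1(C)OB(OC1(C)C)c1c(OCc2ccccc2)cc(OCc2ccccc2)c2c1O[C@H](c1ccc(OCc3ccccc3)c(OCc3ccccc3)c1)[C@@H](O)C2
F4 | step 5 | 3,5,7-tri-O-acetyl-3',4'-O-(diphenylmethylene)-(−)-epicatechin-(6'→8)-5,7,3',4'-tetra-O-benzyl-(+)-catechin | CC(=O)Oc1cc(OC(C)=O)c2c(c1)O[C@H](c1cc3OC(c4ccccc4)(c4ccccc4)Oc3cc1-c1c(OCc3ccccc3)cc(OCc3ccccc3)c3c1O[C@H](c1ccc(OCc4ccccc4)c(OCc4ccccc4)c1)[C@@H](O)C3)[C@H](OC(C)=O)C2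
F5 | step 5 | 3',4'-O-(diphenylmethylene)-(−)-epicatechin-(6'→8)-5,7,3',4'-tetra-O-benzyl-(+)-catechin | Oc1cc(O)c2c(c1)O[C@H](c1cc3OC(c4ccccc4)(c4ccccc4)Oc3cc1-c1c(OCc3ccccc3)cc(OCc3ccccc3)c3c1O[C@H](c1ccc(OCc4ccccc4)c(OCc4ccccc4)c1)[C@@H](O)C3)[C@H](O)C2
F6 | step 2 | 3',4'-O-(phenylboranediyl)-(−)-epicatechin | Oc1cc(O)c2c(c1)O[C@H](c1ccc3OB(c4ccccc4)Oc3c1)[C@H](O)C2
F7 | step 2 | 3,5,7-tri-O-acetyl-3',4'-O-(phenylboranediyl)-(−)-epicatechin | CC(=O)Oc1cc(OC(C)=O)c2c(c1)O[C@H](c1ccc3OB(c4ccccc4)Oc3c1)[C@H](OC(C)=O)C2
F0 | step 6 | none | none
A1 | alternative 1 | 8-bromo-5,7,3',4'-tetra-O-benzyl-(+)-catechin | Brc1c(OCc2ccccc2)cc(OCc2ccccc2)c2c1O[C@H](c1ccc(OCc3ccccc3)c(OCc3ccccc3)c1)[C@@H](O)C2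
A2 | alternative 1 | 6'-(4,4,5,5-tetramethyl-1,3,2-dioxaborolan-2-yl)-5,7,3',4'-tetra-O-benzyl-(−)-epicatechin | O(Cc1ccccc1)c1cc(OCc2ccccc2)c2c(c1)O[C@H](c1cc(OCc3ccccc3)c(OCc3ccccc3)cc1B1OC(C)(C)C(C)(C)O1)[C@H](O)C2
A3 | alternative 2 | 8-[2-formyl-4,5-bis(benzyloxy)phenyl]-5,7,3',4'-tetra-O-benzyl-(+)-catechin | O=Cc1cc(OCc2ccccc2)c(OCc2ccccc2)cc1-c1c(OCc2ccccc2)cc(OCc2ccccc2)c2c1O[C@H](c1ccc(OCc3ccccc3)c(OCc3ccccc3)c1)[C@@H](O)C2
A4 | alternative 2 | 8-{2-[(E)-3-(2,4-bis(benzyloxy)-6-(methoxymethoxy)phenyl)prop-1-enyl]-4,5-bis(benzyloxy)phenyl}-5,7,3',4'-tetra-O-benzyl-(+)-catechin | COCOc1cc(OCc2ccccc2)cc(OCc2ccccc2)c1C/C=C/c1cc(OCc2ccccc2)c(OCc2ccccc2)cc1-c1c(OCc2ccccc2)cc(OCc2ccccc2)c2c1O[C@H](c1ccc(OCc3ccccc3)c(OCc3ccccc3)c1)[C@@H](O)C2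
A5 | alternative 3 | diisopropylsilylene-bridged pair: O3 of 5,7-di-O-acetyl-(−)-epicatechin linked to O7 of 5,3',4'-tri-O-benzyl-(+)-catechin | CC(=O)Oc1cc(OC(C)=O)c2c(c1)O[C@H](c1ccc(O)c(O)c1)[C@H](O[Si](C(C)C)(C(C)C)Oc1cc(OCc3ccccc3)c3c(c1)O[C@H](c1ccc(OCc4ccccc4)c(OCc4ccccc4)c1)[C@@H](O)C3)C2
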